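## Structural features

The target is a longipinane-type sesquiterpenoid diester. Its core is a cyclobutane C4–C5–C11–C10 whose C11/C4 diagonal is spanned by the enone C1(=O)–C2=C3(CH3), a bicyclo[3.1.1]heptenone of the verbenone kind. The C5/C10 diagonal is spanned by C6(CH3)2–C7–C8–C9, which closes the seven-membered ring C5–C6–C7–C8–C9–C10–C11; these locants are used throughout. Four of the six stereocentres (C4, C5, C10, C11) are contiguous on the cyclobutane and their relative configuration is forced by the two bridges. What must be controlled is their absolute sense and their relation to the carbinol centres C7 (tiglate, next to the gem-dimethyl carbon C6) and C9 (angelate, next to the quaternary C10); O7 and O9 are trans. The angelate isomerises to the tiglate with base, nucleophilic catalysts or heat, the enone-flanked cyclobutane is pinene-like and opens with acid, and the two hindered hydroxyls are similar, so acylation must be stepwise and differentiated. The real difficulty is the doubly bridged four-membered ring with the quaternary C10, and placing C7 and C9 correctly relative to it. The key step exploits that C1 is a carbonyl carbon bound to the cyclobutane carbon C11, while C10 and C11 are adjacent members of the seven-membered ring. C1 can therefore be a ketene carbon (C2 its α-carbon) that adds to a C10=C11 alkene of a pre-formed cycloheptene, C1 to C11 and C2 to C10, giving the chrysanthenone-type isomer of the core. Its C2–C10 bond is allylic and α to the cyclobutanone carbonyl; moving C10 along the allyl unit to C4 completes the cyclobutane and the conjugated enone.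

## Logic of the disconnections

The two acyl–oxygen bonds of 21 (at O7, then at O9) and the two silicon–oxygen bonds are cut first, leading through 20, 19 and 18 to 17. The esters, above all the angelate, would not survive hydrazine, strong base or 190 °C, so they go on last. The gain is that every earlier step works on a robust bis-silyl ether. The demand is a reliable order of unmasking (triethylsilyl on O9 before tert-butyldimethylsilyl on O7) and an angeloylation that does not isomerise.

In 17 the C4–C10 bond is cut and C10 is reconnected to C2, which gives 16. The reason is that 16 is the direct skeleton of a ketene–alkene cycloaddition, whereas 17 is not the adduct of any simple cycloaddition. The gain is that the bridged cyclobutane is traded for a cyclobutanone that one step can build. The demand is a clean 1,3-shift of C10 across C2–C3–C4 without loss of the cage.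

In 16 the C3=C4 alkene is moved to the exocyclic position on C3, which gives 15. The reason is that the ketene available from a 3-methylalk-2-enoyl chloride carries its alkene there. The gain is a precursor that matches known ketene chemistry. The demand is a selective alkene shift in which only C4 can deliver hydrogen.

In 15 the bonds C1–C11 and C2–C10 are cut, which leads through the ketene 14 to 13. The reason is that both bonds end on the ring alkene and start on one ketene unit held by the C5 tether. The gain is two rings, two skeletal bonds and three stereocentres in one step from a monocyclic compound. The demand is bridged regiochemistry, addition on the face of the C5 side chain, and a cycloaddition faster than ketene oligomerisation.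

The carbon–chlorine bond of 13, the ester oxygen–carbon bond (12 from 11) and the O9–silicon bond (11 from 10) are functional-group changes. They place the acid-labile and base-labile groups in an order that each reagent tolerates. The demand is neutral formation of the acid chloride next to an allylic silyl ether.

The C9–O bond and the C10=C11 alkene of 10 are traced to the epoxy ketone 9 and then to the enone 8. The reason is that the ring ketone at C11 is needed to attach the side chain at C5 and afterwards has to become the alkene CH. The gain is that one oxygen-transposition sequence sets C9 and produces the alkene. The demand is epoxidation on the face opposite to the substituents at C5 and C7.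

The C4–C5 bond of 8 is cut between the α′-carbon of the enone 6 and the allylic bromide 7. The reason is that this is the only enolisable position of 6 that is not vinylogous. The gain is a convergent union with a commercial five-carbon unit that already holds C1–C4 and the C3 methyl. The demand is control of C5 relative to C7.

The C7–O bond of 6 is traced through 4 to a carbon–boron bond made on eucarvone 1 with 2. The reason is that C7 is the δ-carbon of the dienone. The gain is that the only reagent-controlled stereocentre is set on a commercial achiral ketone. The demand is 1,6- rather than 1,4-addition with high enantioselectivity next to a quaternary carbon.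

## Other disconnections considered

Alternative 1: The cut is the C2=C3 double bond of the ketal-protected enone A2 (the core without the C7 oxygen). It leads back to the meso diketone A1, a cis-1,3-diacetylcyclobutane whose other diagonal carries the seven-membered ring with the C9 ketal. Forward, proline (enantiomer chosen for the drawn configuration of A2) would form the enamine of one enantiotopic acetyl group of A1, add it to the other carbonyl and dehydrate, a desymmetrising aldol condensation of the Hajos–Parrish kind.
- In favour: the reaction type is well understood, needs no temporary bond, and would fix all four core stereocentres, absolute configuration included, in one catalytic step. On this point it is better than the chosen plan, where the core rests on a C5 centre from a possibly unselective alkylation and on an untested 1,3-shift.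
- Against: the hard object, the 1,3-bridged cyclobutane with the quaternary C10, is already present in A1, so the hardest construction is only moved into the synthesis of A1, for which no short route is evident. The aldol must close a strained bridged enone from two hindered methyl ketones and may be slow or reversible. A2 also lacks the C7 oxygen, which would have to be introduced late, next to the gem-dimethyl carbon, with C7 and C9 then set on the finished cage.
- Comparison: the key step is equal to the cycloaddition in step count and better in mechanism, but the preparation of A1 and the late oxidation at C7 should make the whole route longer than the chosen one, where C7 is the first centre set.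

Alternative 2: The cut is C5–C11 and C4–C10 of the bicyclic cyclobutanone A4, back to the open-chain silyloxy-trienoyl chloride A3. Forward, triethylamine would convert A3 to its cross-conjugated vinylketene, which adds across the C10=C11 alkene to give A4, a bicyclo[3.1.1]heptan-6-one with C5 as the ketone and an exocyclic methylene on C3.
- In favour: this copies the known cyclisation of farnesoyl chloride, so the key step is better precedented than the chosen one, and it puts C10 on C4 at once, so no transposition is needed. On both points it is better.
- Against: the seven-membered ring is still missing. It would need a C5–C6 bond between a cyclobutanone carbonyl carbon and the fully substituted end of the prenyl alkene, after which C5 must lose its oxygen and C7 gain one. The enone needs an alkene shift and an allylic oxidation at C1, and the alkene face is chosen only by an open-chain C9 centre.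
- Comparison: the cycloaddition is mechanistically equal to the chosen one, but the hard structural part (a seven-membered ring bridging the cyclobutane, with C7 oxygenated) is left to a long, uncertain endgame. The step count should exceed that of the chosen plan, where the ring and both oxygens are in place before the cycloaddition.

Alternative 3: The cut is the C10–C11 bond of A6 (identical with compound 17), with C10 returned to C1. This leads to the norbornene A5, a bridgehead alcohol at C1 with an endo mesylate at C11 and the seven-membered ring already spanning C5 and C10. Forward, deprotonation of A5 would trigger a semipinacol shift: C10, anti-periplanar to the leaving group, migrates from C1 to C11 while C1 becomes the enone carbonyl, contracting the norbornene to the cyclobutane.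
- In favour: it ends at the same compound as step 11. The 1,2-migration has a defined stereoelectronic requirement and an irreversible carbonyl-forming push; in mechanistic security it is better than the thermal 1,3-shift of the chosen plan.
- Against: A5 is as complex as the target core. It presupposes an intramolecular Diels–Alder reaction of a 5,5-disubstituted 1-silyloxycyclopentadiene onto a trisubstituted dienophile next to the gem-dimethyl carbon, with both oxygen stereocentres on the tether, and then the endo oxygen at C11. The contraction builds the strain of a cyclobutane and must beat migration of the vinylic C2 and fragmentation.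
- Comparison: in step economy it is at best equal. The endgame after A6 is the same, and what is saved on the alkene shift and rearrangement is spent on assembling the cyclopentadiene and its tether.

Key step: step 9

Remark on the chemistry (correction): in the (E)-acid chloride 13 the γ-hydrogens cis to the carbonyl are those of the C3 methyl group, so dehydrochlorination gives the cross-conjugated vinylketene 14 (C3=CH2) and the first cycloadduct 15 has its alkene exocyclic on C3; the C3=C4 isomer 16 is made from it by a separate alkene shift (step 10), with the bonds formed, the rings closed and the skeletons unchanged.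

Remark on the chemistry (assumption): eucarvone 1 and the (E)-bromo ester 7 are taken as purchasable, and the ligand enantiomer in step 1 is the one that gives the (5R)-boronate.

## Route

Step 1
Reactants: 1 eucarvone; 2 bis(pinacolato)diboron
Product: 4 (5R)-5-hydroxy-2,6,6-trimethylcyclohept-3-en-1-one (C2 epimers), via allylboronate 3 (not isolated)
Conditions: CuCl (5 mol %), (R)-1-[(S)-2-(diphenylphosphino)ferrocenyl]ethyldicyclohexylphosphine or its enantiomer (6 mol %), NaOt-Bu (10 mol %), MeOH (2 equiv), THF, 0 °C to rt; then NaBO3·4H2O, THF/H2O, rt
Reagents that add atoms: sodium perborate tetrahydrate, [Na+].[O-]OB=O.O.O.O.O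
Why: Copper-catalysed asymmetric 1,6-conjugate borylation: the copper boryl adds to the δ-carbon (C7) of the dienone, methanol protonates the copper dienolate at the α-carbon, and perborate oxidises C–B to C–O with retention. C7 is set by the chiral bisphosphine, which selects the face of the cis γ,δ-alkene; it is the only reagent-controlled stereocentre of the route.

Step 2
Reactants: 4 (5R)-5-hydroxy-2,6,6-trimethylcyclohept-3-en-1-one
Product: 6 (5R)-5-[(tert-butyldimethylsilyl)oxy]-2,6,6-trimethylcyclohept-2-en-1-one, via conjugated hydroxy enone 5 (not isolated)
Conditions: DBU (0.2 equiv), CH2Cl2, rt; then 2,6-lutidine, TBSOTf, −78 to 0 °C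
Reagents that add atoms: tert-butyldimethylsilyl trifluoromethanesulfonate, CC(C)(C)[Si](C)(C)OS(=O)(=O)C(F)(F)F
Why: Base-mediated alkene migration through the dienolate should give the trisubstituted conjugated enone, the thermodynamic isomer; it is done on the free alcohol because hydroxide is too poor a leaving group for elimination back to 1. The hindered neopentyl-type alcohol is then silylated by the silyl triflate at low temperature, where O-silylation outruns enol silylation.

Step 3
Reactants: 6 (5R)-5-[(tert-butyldimethylsilyl)oxy]-2,6,6-trimethylcyclohept-2-en-1-one; 7 ethyl (E)-4-bromo-3-methylbut-2-enoate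
Product: 8 ethyl (E)-4-[(1R,6R)-6-[(tert-butyldimethylsilyl)oxy]-3,7,7-trimethyl-2-oxocyclohept-3-en-1-yl]-3-methylbut-2-enoate
Conditions: LiN(i-Pr)2 (1.05 equiv), THF, −78 °C; then 7, DMPU, −78 to −30 °C; separation of the C5 epimers
Reagents that add atoms: none
Why: Kinetic α′-deprotonation of the enone (cross-conjugated lithium enolate) and SN2 alkylation by the allylic bromide, as known for the α′-alkylation of isophorone next to its gem-dimethyl carbon. The new centre C5 must be cis to the C7 silyloxy group; face selectivity on this enolate cannot be predicted safely, so the epimers are separated and the unwanted one, epimerisable α to the ketone, is recycled.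

Step 4
Reactants: 8 ethyl (E)-4-[(1R,6R)-6-[(tert-butyldimethylsilyl)oxy]-3,7,7-trimethyl-2-oxocyclohept-3-en-1-yl]-3-methylbut-2-enoate
Product: 9 ethyl (E)-4-[(1R,6R)-6-[(tert-butyldimethylsilyl)oxy]-3,4-epoxy-3,7,7-trimethyl-2-oxocycloheptyl]-3-methylbut-2-enoate (epoxide oxygen trans to the side chain and to the silyloxy group)
Conditions: t-BuOOH, n-BuLi, THF, −78 to −20 °C
Reagents that add atoms: tert-butyl hydroperoxide, CC(C)(C)OO
Why: Weitz–Scheffer epoxidation with lithium tert-butylperoxide, a weakly basic nucleophilic oxidant that should leave the less electrophilic β,β-disubstituted enoate and the C5 centre alone. The peroxide should add to C9 on the face opposite to the C5 side chain and the C7 silyloxy group, as in the trans-selective epoxidation of carvone; this sets C9.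

Step 5
Reactants: 9 epoxy ketone
Product: 10 ethyl (E)-4-[(1S,4R,6R)-6-[(tert-butyldimethylsilyl)oxy]-4-hydroxy-3,7,7-trimethylcyclohept-2-en-1-yl]-3-methylbut-2-enoate
Conditions: N2H4·H2O (3 equiv), AcOH (cat.), MeOH, 0 °C to rt
Reagents that add atoms: none
Why: Wharton transposition: the hydrazone of the epoxy ketone opens the epoxide to an alkenyl diazene that loses N2, so the C9–O bond is untouched, the carbinol keeps the epoxide configuration, and the alkene appears at C10=C11. A short reaction at low temperature should keep hydrazinolysis of the ethyl ester negligible.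

Step 6
Reactants: 10 allylic alcohol
Product: 11 ethyl (E)-4-[(1S,4R,6R)-6-[(tert-butyldimethylsilyl)oxy]-3,7,7-trimethyl-4-[(triethylsilyl)oxy]cyclohept-2-en-1-yl]-3-methylbut-2-enoate
Conditions: TESCl, imidazole, CH2Cl2, 0 °C to rt
Reagents that add atoms: chlorotriethylsilane, CC[Si](Cl)(CC)CC
Why: Standard silylation of a secondary allylic alcohol; the triethylsilyl group is chosen so that O9 can later be freed before O7.

Step 7
Reactants: 11 bis-silyl ether ester
Product: 12 (E)-4-[(1S,4R,6R)-6-[(tert-butyldimethylsilyl)oxy]-3,7,7-trimethyl-4-[(triethylsilyl)oxy]cyclohept-2-en-1-yl]-3-methylbut-2-enoic acid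
Conditions: KOSiMe3 (3 equiv), THF, rt; then aq. KHSO4
Reagents that add atoms: potassium trimethylsilanolate, C[Si](C)(C)[O-].[K+]
Why: Anhydrous silanolate cleavage of the ethyl ester (attack at the acyl carbon, ethoxide leaving as its silyl ether) should leave both silyl ethers and the E alkene untouched.

Step 8
Reactants: 12 acid
Product: 13 (E)-4-[(1S,4R,6R)-6-[(tert-butyldimethylsilyl)oxy]-3,7,7-trimethyl-4-[(triethylsilyl)oxy]cyclohept-2-en-1-yl]-3-methylbut-2-enoyl chloride
Conditions: 1-chloro-N,N,2-trimethylprop-1-en-1-amine (1.2 equiv), CH2Cl2, 0 °C to rt; concentrated and used crude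
Reagents that add atoms: 1-chloro-N,N,2-trimethylprop-1-en-1-amine, CC(C)=C(Cl)N(C)C
Why: The α-chloroenamine converts the acid to the acid chloride under neutral conditions without free HCl, so the acid-labile allylic triethylsilyl ether and the E geometry (methyl cis to the carbonyl) are kept.

Step 9
Reactants: 13 acid chloride
Product: 15 (2S,5S,7R,9R,10S,11R)-tricyclic cyclobutanone with C1 ketone bridging C11 and C2, C2–C10 bond, exocyclic methylene on C3, 7-OTBS and 9-OTES, via vinylketene 14 (not isolated)
Conditions: Et3N (4 equiv), toluene, 110 °C, 13 added over 6 h to 0.005 M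
Reagents that add atoms: none
Why: Triethylamine removes HCl in a 1,4-sense from the C3 methyl group, which is cis to the carbonyl in the (E)-chloride, giving the cross-conjugated vinylketene 14 at low stationary concentration. Its C1=C2 bond then adds to the ring alkene in a thermal, asynchronous [π2s+π2a] cycloaddition: the electrophilic C1 bonds to the less substituted C11 while positive charge builds on the methyl-bearing C10, which closes onto C2. The closest known reaction type is the intramolecular vinylketene–alkene cycloaddition of 3-methylalk-2-enoyl chlorides such as geranoyl and farnesoyl chloride to 2-methylenebicyclo[3.1.1]heptan-6-ones; here the alkene is part of a ring and sits on an allylic carbon of the three-atom tether C3–C4–C5. The six-membered ring C1–C2–C3–C4–C5–C11 closes by attack of C1 on the proximal alkene carbon in the bridged (crossed) mode, and the cyclobutanone C1–C2–C10–C11 closes by the C2–C10 bond in the same event. C11 and C10 are set by suprafacial addition to the alkene face that carries the C5 side chain, so C5 controls both, and the bridgehead C2 is fixed by the bicyclic geometry. The step needs bridged rather than fused regiochemistry, secured by the higher substitution of C10 and the tether length, and cycloaddition rather than ketene oligomerisation, secured by slow addition at high dilution. The C9 silyloxy group lies on the face opposite to the incoming ketene and should not block it.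

Step 10
Reactants: 15 exo-methylene cyclobutanone
Product: 16 (2S,5S,7R,9R,10S,11R)-tricyclic cyclobutanone with C1 ketone bridging C11 and C2, C2–C10 bond, C3=C4 alkene with methyl on C3, 7-OTBS and 9-OTES
Conditions: 5% Pd/C (pre-saturated with H2, then N2), cyclohexane, 60 °C
Reagents that add atoms: none
Why: Palladium hydride addition–elimination moves the exocyclic alkene into the ring, the isomerisation that converts the 2-methylene ketone of the model series into chrysanthenone; only C4 can give up a hydrogen because C2 is a bridgehead, and the trisubstituted alkene is the thermodynamic isomer. A non-protic solvent is used so that the triethylsilyl ether is not cleaved on the catalyst.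

Step 11
Reactants: 16 endocyclic cyclobutanone
Product: 17 (4R,5S,7R,9R,10R,11R)-7-[(tert-butyldimethylsilyl)oxy]-9-[(triethylsilyl)oxy]longipin-2-en-1-one
Conditions: o-xylene (0.01 M), 2,6-di-tert-butyl-4-methylpyridine (0.1 equiv), degassed, sealed silanised tube, 190 °C
Reagents that add atoms: none
Why: Proposed new method: homolysis of the C2–C10 bond, which is allylic, α to the cyclobutanone carbonyl and part of a strained ring, should give a tertiary radical at C10 paired with an oxapentadienyl radical (O–C1–C2–C3–C4) that recloses at C4 to the conjugated enone, the more stable isomer; the closest known reaction types are the thermal 1,3-carbon shift of vinylcyclobutanes (racemisation of α-pinene by shift of its gem-dimethyl bridge, isomerisation of 2-vinylcyclobutyl ketones to cyclohexenes) and the photochemical enone-to-cyclobutanone shift of verbenone, which runs in the opposite direction. C10 stays bonded to C11 on the same face of the six-membered ring, so it keeps its configuration and C4 is set by the cage.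

Step 12
Reactants: 17 bis-silyl enone
Product: 18 (4R,5S,7R,9R,10R,11R)-7-[(tert-butyldimethylsilyl)oxy]-9-hydroxylongipin-2-en-1-one
Conditions: HF·pyridine, pyridine, THF, 0 °C
Reagents that add atoms: none
Why: Buffered HF·pyridine cleaves the triethylsilyl ether much faster than the tert-butyldimethylsilyl ether, and the near-neutral medium should spare the cyclobutane–enone.

Step 13
Reactants: 18 C9 alcohol
Product: 19 (4R,5S,7R,9R,10R,11R)-7-[(tert-butyldimethylsilyl)oxy]-1-oxolongipin-2-en-9-yl (Z)-2-methylbut-2-enoate
Conditions: angelic acid, 2,4,6-trichlorobenzoyl chloride, Et3N, toluene, rt; then 18, 80 °C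
Reagents that add atoms: angelic acid, C/C=C(/C)C(=O)O
Why: Yamaguchi-type acylation through the mixed anhydride of angelic acid, run without a nucleophilic pyridine catalyst, is the established way to esterify hindered alcohols with angelic acid without Z-to-E isomerisation.

Step 14
Reactants: 19 C9 angelate
Product: 20 (4R,5S,7R,9R,10R,11R)-7-hydroxy-1-oxolongipin-2-en-9-yl (Z)-2-methylbut-2-enoate
Conditions: HF·pyridine (excess), THF, 0 °C to rt
Reagents that add atoms: none
Why: Fluoride-assisted cleavage of the hindered silyl ether under acidic, non-nucleophilic conditions, which should neither isomerise the angelate nor move it to the trans-disposed O7.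

Step 15
Reactants: 20 C7 alcohol
Product: 21 (4R,5S,7R,9R,10R,11R)-9-[(Z)-2-methylbut-2-enoyloxy]-1-oxolongipin-2-en-7-yl (E)-2-methylbut-2-enoate (CNP0236543.2)
Conditions: tigloyl chloride, pyridine, DMAP (cat.), CH2Cl2, 0 °C to rt
Reagents that add atoms: tigloyl chloride, C/C=C(\C)C(=O)Cl
Why: Acylation of the neopentyl-type alcohol by the acid chloride with catalytic DMAP; the tiglate is the stable E isomer and the angelate, already an ester, should not isomerise under these conditions.

## Compound list

1 | eucarvone (2,6,6-trimethylcyclohepta-2,4-dien-1-one) | CC1=CC=CC(C)(C)CC1=O | starting material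
2 | bis(pinacolato)diboron | CC1(C)OB(OC1(C)C)B1OC(C)(C)C(C)(C)O1 | starting material
3 | (5R)-2,6,6-trimethyl-5-(4,4,5,5-tetramethyl-1,3,2-dioxaborolan-2-yl)cyclohept-3-en-1-one (C2 epimers) | CC1C=C[C@@H](B2OC(C)(C)C(C)(C)O2)C(C)(C)CC1=O | intermediate (not isolated)
4 | (5R)-5-hydroxy-2,6,6-trimethylcyclohept-3-en-1-one (C2 epimers) | CC1C=C[C@@H](O)C(C)(C)CC1=O | intermediate
5 | (5R)-5-hydroxy-2,6,6-trimethylcyclohept-2-en-1-one | CC1=CC[C@@H](O)C(C)(C)CC1=O | intermediate (not isolated)
6 | (5R)-5-[(tert-butyldimethylsilyl)oxy]-2,6,6-trimethylcyclohept-2-en-1-one | CC1=CC[C@@H](O[Si](C)(C)C(C)(C)C)C(C)(C)CC1=O | intermediate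
7 | ethyl (E)-4-bromo-3-methylbut-2-enoate | CCOC(=O)/C=C(\C)CBr | starting material
8 | ethyl (E)-4-[(1R,6R)-6-[(tert-butyldimethylsilyl)oxy]-3,7,7-trimethyl-2-oxocyclohept-3-en-1-yl]-3-methylbut-2-enoate (side chain cis to the silyloxy group) | CCOC(=O)/C=C(\C)C[C@@H]1C(C)(C)[C@H](O[Si](C)(C)C(C)(C)C)CC=C(C)C1=O | intermediate
9 | ethyl (E)-4-[(1R,6R)-6-[(tert-butyldimethylsilyl)oxy]-3,4-epoxy-3,7,7-trimethyl-2-oxocycloheptyl]-3-methylbut-2-enoate (epoxide oxygen trans to side chain and silyloxy group) | CCOC(=O)/C=C(\C)C[C@@H]1C(C)(C)[C@H](O[Si](C)(C)C(C)(C)C)C[C@H]2O[C@@]2(C)C1=O | intermediate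
10 | ethyl (E)-4-[(1S,4R,6R)-6-[(tert-butyldimethylsilyl)oxy]-4-hydroxy-3,7,7-trimethylcyclohept-2-en-1-yl]-3-methylbut-2-enoate | CCOC(=O)/C=C(\C)C[C@@H]1C(C)(C)[C@H](O[Si](C)(C)C(C)(C)C)C[C@@H](O)C(C)=C1 | intermediate
11 | ethyl (E)-4-[(1S,4R,6R)-6-[(tert-butyldimethylsilyl)oxy]-3,7,7-trimethyl-4-[(triethylsilyl)oxy]cyclohept-2-en-1-yl]-3-methylbut-2-enoate | CCOC(=O)/C=C(\C)C[C@@H]1C(C)(C)[C@H](O[Si](C)(C)C(C)(C)C)C[C@@H](O[Si](CC)(CC)CC)C(C)=C1 | intermediate
12 | (E)-4-[(1S,4R,6R)-6-[(tert-butyldimethylsilyl)oxy]-3,7,7-trimethyl-4-[(triethylsilyl)oxy]cyclohept-2-en-1-yl]-3-methylbut-2-enoic acid | OC(=O)/C=C(\C)C[C@@H]1C(C)(C)[C@H](O[Si](C)(C)C(C)(C)C)C[C@@H](O[Si](CC)(CC)CC)C(C)=C1 | intermediate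
13 | (E)-4-[(1S,4R,6R)-6-[(tert-butyldimethylsilyl)oxy]-3,7,7-trimethyl-4-[(triethylsilyl)oxy]cyclohept-2-en-1-yl]-3-methylbut-2-enoyl chloride | ClC(=O)/C=C(\C)C[C@@H]1C(C)(C)[C@H](O[Si](C)(C)C(C)(C)C)C[C@@H](O[Si](CC)(CC)CC)C(C)=C1 | intermediate (key-step precursor)
14 | 3-{[(1S,4R,6R)-6-[(tert-butyldimethylsilyl)oxy]-3,7,7-trimethyl-4-[(triethylsilyl)oxy]cyclohept-2-en-1-yl]methyl}buta-1,3-dien-1-one | O=C=CC(=C)C[C@@H]1C(C)(C)[C@H](O[Si](C)(C)C(C)(C)C)C[C@@H](O[Si](CC)(CC)CC)C(C)=C1 | intermediate (not isolated)
15 | (2S,5S,7R,9R,10S,11R)-tricyclic cyclobutanone: C1 ketone bridging C11 and C2, C2–C10 bond, exocyclic methylene on C3, 7-OTBS, 9-OTES | O=C1[C@H]2C(=C)C[C@@H]3C(C)(C)[C@H](O[Si](C)(C)C(C)(C)C)C[C@@H](O[Si](CC)(CC)CC)[C@@]2(C)[C@H]13 | intermediate (key-step product)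
16 | (2S,5S,7R,9R,10S,11R)-tricyclic cyclobutanone: C1 ketone bridging C11 and C2, C2–C10 bond, C3=C4 alkene, 7-OTBS, 9-OTES | O=C1[C@H]2C(C)=C[C@@H]3C(C)(C)[C@H](O[Si](C)(C)C(C)(C)C)C[C@@H](O[Si](CC)(CC)CC)[C@@]2(C)[C@H]13 | intermediate
17 | (4R,5S,7R,9R,10R,11R)-7-[(tert-butyldimethylsilyl)oxy]-9-[(triethylsilyl)oxy]longipin-2-en-1-one | CC[Si](CC)(CC)O[C@@H]1C[C@@H](O[Si](C)(C)C(C)(C)C)C(C)(C)[C@@H]2[C@H]3C(=O)C=C(C)[C@@H]2[C@]31C | intermediate
18 | (4R,5S,7R,9R,10R,11R)-7-[(tert-butyldimethylsilyl)oxy]-9-hydroxylongipin-2-en-1-one | O[C@@H]1C[C@@H](O[Si](C)(C)C(C)(C)C)C(C)(C)[C@@H]2[C@H]3C(=O)C=C(C)[C@@H]2[C@]31C | intermediate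
19 | (4R,5S,7R,9R,10R,11R)-7-[(tert-butyldimethylsilyl)oxy]-1-oxolongipin-2-en-9-yl (Z)-2-methylbut-2-enoate | C/C=C(/C)C(=O)O[C@@H]1C[C@@H](O[Si](C)(C)C(C)(C)C)C(C)(C)[C@@H]2[C@H]3C(=O)C=C(C)[C@@H]2[C@]31C | intermediate
20 | (4R,5S,7R,9R,10R,11R)-7-hydroxy-1-oxolongipin-2-en-9-yl (Z)-2-methylbut-2-enoate | C/C=C(/C)C(=O)O[C@@H]1C[C@@H](O)C(C)(C)[C@@H]2[C@H]3C(=O)C=C(C)[C@@H]2[C@]31C | intermediate
21 | (4R,5S,7R,9R,10R,11R)-9-[(Z)-2-methylbut-2-enoyloxy]-1-oxolongipin-2-en-7-yl (E)-2-methylbut-2-enoate (CNP0236543.2) | C/C=C(/C)C(=O)O[C@@H]1C[C@@H](OC(=O)/C(C)=C/C)C(C)(C)[C@@H]2[C@H]3C(=O)C=C(C)[C@@H]2[C@]31C | target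

Total step count: 15. Longest linear sequence: 15 steps (from 1; 2 and 7 enter in steps 1 and 3).

## Least certain steps and fallbacks

Step 11 (carries the label; riskiest). The most likely failure is diversion of the C2–C10 cleavage into hydrogen transfer from C9, whose hydrogen is syn to the C3=C4 alkene; this would open the ring to a silyl enol ether. Cycloreversion to a vinylketene is a second diversion. Both need temperatures similar to the wanted reclosure at C4. The fallback uses known reactions on a changed substrate; it sets out from 16 and comes back at 21. Selective removal of the triethylsilyl group (HF·pyridine, pyridine, THF) should give the 9-hydroxy cyclobutanone F1, and Dess–Martin oxidation the 1,9-diketone F2. In F2 the C2–C10 bond is the ring bond of a 2-vinylcyclobutyl ketone, C9 carries no hydrogen to transfer, and the C10 radical is stabilised by the C9 carbonyl. Gentle heating (toluene, 80–110 °C) should then give the 9-oxo enone F3 by the thermal 1,3-shift of 2-vinylcyclobutyl ketones to cyclohex-3-enyl ketones, known from the isomerisation of enone–diene [2+2] adducts to formal Diels–Alder adducts. HF·pyridine frees O7 to give the hydroxy diketone F4. An Evans–Tishchenko reduction with tiglaldehyde and catalytic SmI2 delivers hydride from the O7 hemiacetal to C9; this sets the 7,9-anti relationship and leaves the tiglate on O7, giving the hydroxy tiglate F5. Angeloylation of F5 as in step 13 gives 21. Hydride reduction of F3 with O7 still silylated is avoided because attack anti to the silyloxy group would give the wrong C9 epimer.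

Step 9 (key step). The most likely failure is consumption of the ketene by oligomerisation, or by deprotonation at C4 to a conjugated dienylketene that cannot reach the alkene, before the slow cycloaddition that must create the quaternary C10 next to the silyloxy-bearing C9. The fallback changes how the ketene is made; it sets out from 11 and comes back at 15. Deconjugation of 11 (LiN(i-Pr)2, HMPA, THF, −78 °C, then kinetic protonation with AcOH) should give the β,γ-unsaturated ester F6 with the methylene already on C3. Cold LiOH gives the acid F7 and the α-chloroenamine of step 8 gives the acid chloride F8. Ordinary 1,2-dehydrochlorination of F8 with Et3N at room temperature forms the same vinylketene 14 with unambiguous regiochemistry and without prolonged heating of amine hydrochloride; heating the dilute solution then gives 15.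

Step 3. The most likely failure is poor or reversed facial selectivity at C5, because the enolate carbon lies between the carbonyl and a gem-dimethyl carbon and the directing C7 group is two atoms away. The fallback sets the centre by protonation instead of alkylation; it sets out from 6 and comes back at 8. The lithium enolate of 6 is added to ethyl (E)-3-methyl-4-oxobut-2-enoate to give the aldol adduct F9. Dehydration (MsCl, Et3N; then DBU) gives the cross-conjugated dienone ester F10. Conjugate reduction of the exocyclic C4=C5 bond with [(Ph3P)CuH]6, followed by kinetic protonation of the resulting enolate, delivers the hydrogen to the face that an alkyl halide would have taken, so it should favour the epimer that the alkylation disfavours, namely 8.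

Step 1. The most likely failure is 1,4- instead of 1,6-addition, with low enantioselectivity, because the δ-carbon is next to a quaternary centre. The fallback replaces boron addition by oxygen transfer; it sets out from 1 and comes back at 4. Jacobsen epoxidation of the cis γ,δ-alkene, which is conjugated and flanked by a quaternary carbon like a 2,2-dimethylchromene, uses [N,N′-bis(3,5-di-tert-butylsalicylidene)-1,2-cyclohexanediaminato]manganese chloride (5 mol %), NaOCl and 4-phenylpyridine N-oxide in CH2Cl2 at 0 °C and should give the epoxy enone F11. SmI2 (THF/MeOH, −78 °C) then cleaves the γ C–O bond of this vinylogous epoxy ketone to the δ-hydroxy β,γ-enone 4 with the C7 configuration retained.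

## Further compounds

F1 | step 11 | 9-hydroxy cyclobutanone (16 with free O9) | O=C1[C@H]2C(C)=C[C@@H]3C(C)(C)[C@H](O[Si](C)(C)C(C)(C)C)C[C@@H](O)[C@@]2(C)[C@H]13
F2 | step 11 | 1,9-diketone (16 with C9 ketone) | O=C1[C@H]2C(C)=C[C@@H]3C(C)(C)[C@H](O[Si](C)(C)C(C)(C)C)CC(=O)[C@@]2(C)[C@H]13
F3 | step 11 | (4R,5S,7R,10R,11R)-7-[(tert-butyldimethylsilyl)oxy]longipin-2-ene-1,9-dione | O=C1C[C@@H](O[Si](C)(C)C(C)(C)C)C(C)(C)[C@@H]2[C@H]3C(=O)C=C(C)[C@@H]2[C@]31C
F4 | step 11 | (4R,5S,7R,10R,11R)-7-hydroxylongipin-2-ene-1,9-dione | O=C1C[C@@H](O)C(C)(C)[C@@H]2[C@H]3C(=O)C=C(C)[C@@H]2[C@]31C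
F5 | step 11 | (4R,5S,7R,9R,10R,11R)-9-hydroxy-1-oxolongipin-2-en-7-yl (E)-2-methylbut-2-enoate | O[C@@H]1C[C@@H](OC(=O)/C(C)=C/C)C(C)(C)[C@@H]2[C@H]3C(=O)C=C(C)[C@@H]2[C@]31C
F6 | step 9 | ethyl 3-{[(1S,4R,6R)-6-[(tert-butyldimethylsilyl)oxy]-3,7,7-trimethyl-4-[(triethylsilyl)oxy]cyclohept-2-en-1-yl]methyl}but-3-enoate | CCOC(=O)CC(=C)C[C@@H]1C(C)(C)[C@H](O[Si](C)(C)C(C)(C)C)C[C@@H](O[Si](CC)(CC)CC)C(C)=C1
F7 | step 9 | 3-{[(1S,4R,6R)-6-[(tert-butyldimethylsilyl)oxy]-3,7,7-trimethyl-4-[(triethylsilyl)oxy]cyclohept-2-en-1-yl]methyl}but-3-enoic acid | OC(=O)CC(=C)C[C@@H]1C(C)(C)[C@H](O[Si](C)(C)C(C)(C)C)C[C@@H](O[Si](CC)(CC)CC)C(C)=C1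
F8 | step 9 | 3-{[(1S,4R,6R)-6-[(tert-butyldimethylsilyl)oxy]-3,7,7-trimethyl-4-[(triethylsilyl)oxy]cyclohept-2-en-1-yl]methyl}but-3-enoyl chloride | ClC(=O)CC(=C)C[C@@H]1C(C)(C)[C@H](O[Si](C)(C)C(C)(C)C)C[C@@H](O[Si](CC)(CC)CC)C(C)=C1
F9 | step 3 | ethyl (E)-4-[(6R)-6-[(tert-butyldimethylsilyl)oxy]-3,7,7-trimethyl-2-oxocyclohept-3-en-1-yl]-4-hydroxy-3-methylbut-2-enoate (diastereomers at the two new centres) | CCOC(=O)/C=C(\C)C(O)C1C(C)(C)[C@H](O[Si](C)(C)C(C)(C)C)CC=C(C)C1=O
F10 | step 3 | ethyl (2E)-4-[(6R)-6-[(tert-butyldimethylsilyl)oxy]-3,7,7-trimethyl-2-oxocyclohept-3-en-1-ylidene]-3-methylbut-2-enoate | CCOC(=O)/C=C(\C)C=C1C(=O)C(C)=CC[C@@H](O[Si](C)(C)C(C)(C)C)C1(C)C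
F11 | step 1 | (4R,5S)-4,5-epoxy-2,6,6-trimethylcyclohept-2-en-1-one | CC1=C[C@H]2O[C@H]2C(C)(C)CC1=O
A1 | alternative 1 | meso cis-diacetyl bicyclo[4.1.1]octane with C9 ethylene ketal | O1CCOC12CCC(C)(C)[C@@H]3[C@@H](C(C)=O)[C@@]2(C)[C@H]3C(C)=O
A2 | alternative 1 | longipinenone core as its C9 ethylene ketal | O1CCOC12CCC(C)(C)[C@@H]3[C@H]4C(=O)C=C(C)[C@@H]3[C@]42C
A3 | alternative 2 | (2E,6E,8R)-8-[(tert-butyldimethylsilyl)oxy]-3,7,11-trimethyldodeca-2,6,10-trienoyl chloride | ClC(=O)/C=C(\C)CC/C=C(\C)[C@H](O[Si](C)(C)C(C)(C)C)CC=C(C)C
A4 | alternative 2 | bicyclic cyclobutanone (C5 ketone, exocyclic methylene on C3, quaternary C10 with the silyloxy prenyl chain) | CC(C)=CC[C@@H](O[Si](C)(C)C(C)(C)C)[C@@]1(C)[C@@H]2CCC(=C)[C@H]1C2=O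
A5 | alternative 3 | tricyclic norbornene: C1 bridgehead alcohol, endo C11 mesylate, 7-OTBS, 9-OTES | CS(=O)(=O)O[C@@H]1[C@H]2C(C)(C)[C@H](O[Si](C)(C)C(C)(C)C)C[C@@H](O[Si](CC)(CC)CC)[C@]3(C)[C@H]2C(C)=C[C@]13O
A6 | alternative 3 | 7,9-bis-silylated longipinenone core (identical with 17) | CC[Si](CC)(CC)O[C@@H]1C[C@@H](O[Si](C)(C)C(C)(C)C)C(C)(C)[C@@H]2[C@H]3C(=O)C=C(C)[C@@H]2[C@]31C
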